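The earlier runs and the new flask come from a simulation from invented constants.

The second substrate was my suspect, so I ranked the earlier runs by rate, fastest first.

the same everywhere: starting material 0.050 M

| flask | second substrate | enzyme | remark |
|---|---|---|---|
| spring | 0.050 M | 2.4 µM | run made earlier |
| summer | 0.050 M | 5.4 µM | run made earlier |
| midnight | 0.075 M | 3.6 µM | run made earlier |
| flask | 0.0500 M | 3.6 µM |  |

- spring (time / s: target / %): 20.0: 0; 40.0: 0; 60.0: 3; 80.0: 6; 90.0: 5; 120: 9
- summer (time / s: target / %): 10.0: 2; 25.0: 7; 40.0: 9; 60.0: 8; 90.0: 33; 120: 42
- midnight (time / s: target / %): 10.0: 2; 30.0: 4; 60.0: 0; 80.0: 6; 120: 7

(scatter of a reading: 2 percentage points)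

- the numbers in the tables scatter with a standard deviation of 2 percentage points

- apparent order in second substrate when 50% of the starting material are converted (percent change of the rate of making target for one percent more second substrate charged)

On the top rung stood the late summer run: from 60.0 s to 120 s it made target at 0.340 /min as a fraction of the charge, as read from the scattered points. Over its first 40.0 s the same run managed 0.135 /min, slower, so the summer flask sped up as it ran, and the late stretch stayed above the other averages here. Below it came the spring run, averaging 0.0450 /min to 120 s. The midnight run averaged 0.0350 /min to 120 s, a little lower, though the gap lay within the scatter of 2 points. Yet midnight had more enzyme than spring, and more second substrate too, at 0.075 M. I read this as second substrate holding the enzyme and releasing it as it was used.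

For the flask I took the symmetric case as my zero: equal charges, lost one for one. At 50% conversion that case leaves 0.0250 M of second substrate. When a fixed amount has gone, extra charge counts for more in what remains, so I named the leverage, charge over what is left, 2.00. A rate following free enzyme, with the enzyme wholly held, has order −1 in what remains, so I reckoned −2.00. The forecast also gave −2, since the leverage “doubles the apparent order”.

The flask gave −2.3.

    starting material + enzyme ⇌ complex A (K = 24.0 /M, k = 53400 /M/s)
    complex A → enzyme + target (k = 423 /s)
    second substrate + enzyme ⇌ complex B (K = 1700 /M, k = 1.72 × 10⁵ /M/s)
    complex B → enzyme + second product (k = 152 /s)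
    starting material → uncatalysed product (k = 0.00813 /s)

At 1.00 min, before the 1.20 min at which 50% conversion came, the flask held 39.1% of its second substrate but 56.8% of its starting material, so the loss had not been one for one. The leverage there was 2.55, above my 2.00. Complex B, the resting state, held 89.4% of the enzyme then, more than the 6.73% free and the 3.85% in complex A.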